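The route rests on disconnecting C6–C7 in the seven-membered ring A. The feature exploited is the 1,4-relationship of the C6 oxygen and the C9 carbonyl across ring A, backed by the C4 hydroxyl of ring B lying cis to C6. Reductive coupling of a C6 aldehyde with the methylene terminus (C7) of a C7=C8(CH3)–C9=O enone by SmI2 closes ring A, creates the C6 carbinol and leaves the C9 ketone for later desaturation, all in one operation. The substrate is a cyclopentane (ring B) whose C5 carries the aldehyde carbon C6, whose quaternary C1 carries a CH2–CO–C(CH3)=CH2 chain trans to it, and whose C4 holds the free tertiary hydroxyl and the isopropyl group.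

Key step: step 11

Numbering: daucane numbering is used for atoms; ring B = C1(CH3)–C2–C3–C4(OH)(i-Pr)–C5(H), ring A = C5–C6(O)–C7–C8(CH3)–C9(=O)–C10–C1. The target is 1R,4R,5S,6S, with the C1 methyl and C4 hydroxyl on one face and H5 and the C6 oxygen on the other.

Assumption: the enantiomer of the carbene ligand in step 1 is taken to be the one that forms C1 as drawn (S in compound 5); the sense of induction is to be verified on compound 10.

Step 1
Reactants: 1 3-methylcyclopent-2-en-1-one; 2 ethynyltrimethylsilane
Product: 5 (S)-trimethyl({3-methyl-3-[1-(trimethylsilyl)ethenyl]cyclopent-1-en-1-yl}oxy)silane, via alkenylalane 3 (not isolated), via aluminium enolate 4 (not isolated)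
Conditions: 2, i-Bu2AlH, hexane (THF additive), 55 °C; then 1, Cu(OTf)2 (5 mol %), chiral sulfonate-bearing imidazolinium carbene precursor (5 mol %, pre-metalated with Ag2O), THF, −78 → −30 °C; then Me3SiOTf, −78 → 0 °C
Reagents that add atoms: trimethylsilyl trifluoromethanesulfonate, C[Si](C)(C)OS(=O)(=O)C(F)(F)F
Why: Copper-catalysed enantioselective conjugate addition of a silyl-substituted alkenylaluminium (made by hydroalumination, silicon directing aluminium to its own carbon) is an established way to vinyl-type quaternary carbons on β-methyl cycloalkenones, the chiral carbene–copper complex choosing the enone face so that C1 should form with S configuration, and O-silylation of the aluminium enolate fixes the enolate toward C5.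

Step 2
Reactants: 5 (S)-trimethyl({3-methyl-3-[1-(trimethylsilyl)ethenyl]cyclopent-1-en-1-yl}oxy)silane; 6 formaldehyde
Product: 8 (2S,3S)-2-(hydroxymethyl)-3-methyl-3-[1-(trimethylsilyl)ethenyl]cyclopentan-1-one (CH2OH cis to the methyl group), via lithium enolate 7 (not isolated)
Conditions: MeLi, THF, 0 °C → rt; then 6 (gas from cracked paraformaldehyde), −78 °C; aq. NH4Cl
Reagents that add atoms: none
Why: Methyllithium cleaves the O–Si bond to the regiodefined lithium enolate, whose aldol addition to monomeric formaldehyde (regiospecific hydroxymethylation) should occur on the face of C5 away from the bulky 1-(trimethylsilyl)vinyl group on the neighbouring quaternary carbon, which places CH2OH cis to the C1 methyl (2S).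

Step 3
Reactants: 8 (2S,3S)-2-(hydroxymethyl)-3-methyl-3-[1-(trimethylsilyl)ethenyl]cyclopentan-1-one
Product: 9 (2S,3S)-2-{[tert-butyl(diphenyl)silyl]oxymethyl}-3-methyl-3-[1-(trimethylsilyl)ethenyl]cyclopentan-1-one
Conditions: t-BuPh2SiCl, imidazole, CH2Cl2, 0 °C → rt
Reagents that add atoms: tert-butyl(chloro)diphenylsilane, CC(C)(C)[Si](Cl)(c1ccccc1)c1ccccc1
Why: Imidazole-promoted silylation of the primary alcohol gives a tert-butyldiphenylsilyl ether, chosen because it should withstand the acid of step 4 and the organometallic steps 5 to 8 and because it shields one face of the ketone.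

Step 4
Reactants: 9 (2S,3S)-2-{[tert-butyl(diphenyl)silyl]oxymethyl}-3-methyl-3-[1-(trimethylsilyl)ethenyl]cyclopentan-1-one
Product: 10 (2S,3R)-2-{[tert-butyl(diphenyl)silyl]oxymethyl}-3-ethenyl-3-methylcyclopentan-1-one
Conditions: CF3CO2H, CH2Cl2, 0 °C → rt; aq. NaHCO3
Reagents that add atoms: none
Why: Acid-mediated protodesilylation of the vinylsilane (electrophilic ipso-substitution, the cationic intermediate being stabilised by the carbon–silicon bond) unmasks the vinyl group, and a short cold exposure is meant to spare the C5 centre next to the ketone and the acid-stable silyl ether (the descriptor at C1 changes to R only through priorities).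

Step 5
Reactants: 10 (2S,3R)-2-{[tert-butyl(diphenyl)silyl]oxymethyl}-3-ethenyl-3-methylcyclopentan-1-one; 11 isopropylmagnesium chloride
Product: 12 (1R,2S,3R)-2-{[tert-butyl(diphenyl)silyl]oxymethyl}-3-ethenyl-3-methyl-1-(propan-2-yl)cyclopentan-1-ol
Conditions: LaCl3·2LiCl, THF, 0 °C; then 11, 0 °C; aq. NH4Cl
Reagents that add atoms: none
Why: Lanthanum-salt-promoted Grignard 1,2-addition, which suppresses enolisation and β-hydride reduction by the secondary reagent, should take place on the face of the C4 carbonyl opposite the adjacent CH2OSi group, so that the new hydroxyl is cis to C6 and to the C1 methyl (1R in this compound).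

Step 6
Reactants: 12 (1R,2S,3R)-2-{[tert-butyl(diphenyl)silyl]oxymethyl}-3-ethenyl-3-methyl-1-(propan-2-yl)cyclopentan-1-ol
Product: 14 (1R,2S,3R)-2-{[tert-butyl(diphenyl)silyl]oxymethyl}-3-(2-hydroxyethyl)-3-methyl-1-(propan-2-yl)cyclopentan-1-ol, via alkylborane 13 (not isolated)
Conditions: 9-BBN, THF, rt → 50 °C; then aq. NaOH, H2O2, 0 °C → rt
Reagents that add atoms: hydrogen peroxide, OO
Why: Anti-Markovnikov hydroboration with 9-BBN places boron on the terminal carbon (C9) of the vinyl group and oxidation with retention gives the primary alcohol; no stereocentre is formed.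

Step 7
Reactants: 14 (1R,2S,3R)-2-{[tert-butyl(diphenyl)silyl]oxymethyl}-3-(2-hydroxyethyl)-3-methyl-1-(propan-2-yl)cyclopentan-1-ol
Product: 15 2-[(1R,2S,3R)-2-{[tert-butyl(diphenyl)silyl]oxymethyl}-3-hydroxy-1-methyl-3-(propan-2-yl)cyclopentyl]acetaldehyde
Conditions: Dess–Martin periodinane, NaHCO3, CH2Cl2, 0 °C → rt
Reagents that add atoms: none
Why: Dess–Martin oxidation converts the primary alcohol to the aldehyde without touching the tertiary alcohol or the silyl ether, and the C4 hydroxyl, being trans to the acetaldehyde chain on the ring, cannot close a lactol.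

Step 8
Reactants: 15 2-[(1R,2S,3R)-2-{[tert-butyl(diphenyl)silyl]oxymethyl}-3-hydroxy-1-methyl-3-(propan-2-yl)cyclopentyl]acetaldehyde; 16 2-bromopropene
Product: 18 (1R,2S,3R)-2-{[tert-butyl(diphenyl)silyl]oxymethyl}-3-(2-hydroxy-3-methylbut-3-en-1-yl)-3-methyl-1-(propan-2-yl)cyclopentan-1-ol (both epimers at the new carbinol), via isopropenylmagnesium bromide 17 (not isolated)
Conditions: 16, Mg, THF, rt → 40 °C; then 15, THF, −78 → 0 °C; aq. NH4Cl
Reagents that add atoms: none
Why: Grignard 1,2-addition of the isopropenyl reagent to the aldehyde (one further equivalent is consumed by the tertiary hydroxyl) brings in C8, its methyl group and C7; the new carbinol centre forms without control, which does not matter because it is oxidised in step 10.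

Step 9
Reactants: 18 (1R,2S,3R)-2-{[tert-butyl(diphenyl)silyl]oxymethyl}-3-(2-hydroxy-3-methylbut-3-en-1-yl)-3-methyl-1-(propan-2-yl)cyclopentan-1-ol
Product: 19 (1R,2S,3R)-3-(2-hydroxy-3-methylbut-3-en-1-yl)-2-(hydroxymethyl)-3-methyl-1-(propan-2-yl)cyclopentan-1-ol (both carbinol epimers)
Conditions: Bu4NF, THF, rt; aq. NH4Cl
Reagents that add atoms: none
Why: Fluoride-mediated cleavage of the silyl ether frees the C6 hydroxyl under conditions that leave the allylic and tertiary alcohols untouched.

Step 10
Reactants: 19 (1R,2S,3R)-3-(2-hydroxy-3-methylbut-3-en-1-yl)-2-(hydroxymethyl)-3-methyl-1-(propan-2-yl)cyclopentan-1-ol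
Product: 20 (1R,2R,5R)-2-hydroxy-5-methyl-5-(3-methyl-2-oxobut-3-en-1-yl)-2-(propan-2-yl)cyclopentane-1-carbaldehyde
Conditions: Dess–Martin periodinane (3 equiv), NaHCO3, CH2Cl2, 0 °C → rt; used at once
Reagents that add atoms: none
Why: Dess–Martin oxidation of the primary and the allylic secondary hydroxyl in one operation gives the keto aldehyde while the tertiary C4 hydroxyl is inert; the product, a β-hydroxy aldehyde and α-methylene ketone, is kept buffered and is not stored.

Step 11
Reactants: 20 (1R,2R,5R)-2-hydroxy-5-methyl-5-(3-methyl-2-oxobut-3-en-1-yl)-2-(propan-2-yl)cyclopentane-1-carbaldehyde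
Product: 21 (1R,4R,5S,6S)-4,6-dihydroxydaucan-9-one (4β,6α-diol; both C8 epimers)
Conditions: SmI2 (2.5 equiv), t-BuOH (3 equiv), THF, −78 → 0 °C, slow addition of 20 to 0.005 M
Reagents that add atoms: none
Why: Electron transfer from SmI2 to the C6 aldehyde, helped by the neighbouring C4 hydroxyl binding samarium, gives a ketyl whose carbon radical adds to the methylene terminus C7 of the enone; the C8 α-keto radical is then reduced by a second SmI2 to the enolate of trivalent samarium and protonation returns the C9 ketone (should the enone accept the first electron instead, its β-carbon couples with the aldehyde and the same bond results). The closest known reaction type is the SmI2-mediated ketyl–olefin reductive cyclisation of an aldehyde onto an α,β-unsaturated carbonyl compound. Ring A is closed in the 7-endo-trig mode, C7 and C8 both ending inside the new ring. C6 is controlled by a chair-like transition state in which the oxygen, held to the cis C4 oxygen through trivalent samarium, takes the pseudo-equatorial site and so escapes the 1,3-diaxial contact with the angular C1 methyl, which should put O6 on the face of H5 (6S); C8 comes from unselective protonation of the enolate and is removed again in step 15. The step needs C6–C7 coupling in preference to aldehyde dimerisation, simple reduction and attack on the C9 carbonyl carbon: slow addition at high dilution disfavours the bimolecular path, the nucleophilic ketyl is polarity-matched with the unhindered β-carbon, and the trans arrangement of the two chains on ring B makes the alternative five-membered pinacol closure a strained trans-fused bicyclo[3.3.0]octane while the trans-fused five–seven product is unstrained.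

Step 12
Reactants: 22 p-coumaric acid
Product: 24 (E)-3-{4-[(tert-butyldimethylsilyl)oxy]phenyl}prop-2-enoic acid, via bis-silyl compound 23 (not isolated)
Conditions: t-BuMe2SiCl, imidazole, DMF, rt; then AcOH/THF/H2O, rt
Reagents that add atoms: tert-butyl(chloro)dimethylsilane, CC(C)(C)[Si](C)(C)Cl
Why: Silylation of both acidic groups followed by selective hydrolysis of the labile silyl ester under mild acid, to which the aryl silyl ether is stable, gives the phenol-protected acid.

Step 13
Reactants: 21 (1R,4R,5S,6S)-4,6-dihydroxydaucan-9-one; 24 (E)-3-{4-[(tert-butyldimethylsilyl)oxy]phenyl}prop-2-enoic acid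
Product: 25 (1R,4R,5S,6S)-4-hydroxy-9-oxodaucan-6-yl (E)-3-{4-[(tert-butyldimethylsilyl)oxy]phenyl}prop-2-enoate (both C8 epimers)
Conditions: EDC·HCl, DMAP, CH2Cl2, 0 °C → rt
Reagents that add atoms: none
Why: Carbodiimide/DMAP (Steglich) esterification acylates the secondary C6 hydroxyl with retention of configuration, the tertiary C4 hydroxyl being too hindered to react.

Step 14
Reactants: 25 (1R,4R,5S,6S)-4-hydroxy-9-oxodaucan-6-yl (E)-3-{4-[(tert-butyldimethylsilyl)oxy]phenyl}prop-2-enoate
Product: 26 (1R,4R,5S,6S)-4,9-bis(trimethylsilyloxy)dauc-8-en-6-yl (E)-3-{4-[(tert-butyldimethylsilyl)oxy]phenyl}prop-2-enoate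
Conditions: Me3SiOTf, Et3N, CH2Cl2, −20 → 0 °C
Reagents that add atoms: trimethylsilyl trifluoromethanesulfonate, C[Si](C)(C)OS(=O)(=O)C(F)(F)F
Why: Soft enolisation with a silyl triflate and amine base gives the silyl enol ether toward the more substituted C8 and silylates the C4 hydroxyl at the same time; any enol ether formed toward C10 cannot be dehydrogenated, because C1 carries no hydrogen, and returns ketone 25 on work-up.

Step 15
Reactants: 26 (1R,4R,5S,6S)-4,9-bis(trimethylsilyloxy)dauc-8-en-6-yl (E)-3-{4-[(tert-butyldimethylsilyl)oxy]phenyl}prop-2-enoate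
Product: 27 (1R,4R,5S,6S)-9-oxo-4-(trimethylsilyloxy)dauc-7-en-6-yl (E)-3-{4-[(tert-butyldimethylsilyl)oxy]phenyl}prop-2-enoate
Conditions: Pd(OAc)2 (1.1 equiv), MeCN, rt
Reagents that add atoms: none
Why: Saegusa–Ito oxidation, in which palladation of the silyl enol ether at C8 and β-hydride elimination from C7 introduce the C7=C8 double bond and thereby remove the uncontrolled C8 centre.

Step 16
Reactants: 27 (1R,4R,5S,6S)-9-oxo-4-(trimethylsilyloxy)dauc-7-en-6-yl (E)-3-{4-[(tert-butyldimethylsilyl)oxy]phenyl}prop-2-enoate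
Product: 28 (1R,4R,5S,6S)-4-hydroxy-9-oxodauc-7-en-6-yl (E)-3-(4-hydroxyphenyl)prop-2-enoate (CNP0310968.1)
Conditions: Bu4NF, AcOH, THF, 0 °C
Reagents that add atoms: none
Why: Fluoride cleaves the aryl tert-butyldimethylsilyl ether and the tertiary trimethylsilyl ether, and acetic acid buffers the phenoxide and alkoxide so that the cinnamate ester, the enone and the C6 centre should stay untouched.

Compound list
1 | 3-methylcyclopent-2-en-1-one | CC1=CC(=O)CC1 | starting material
2 | ethynyltrimethylsilane | C#C[Si](C)(C)C | starting material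
3 | diisobutyl[1-(trimethylsilyl)ethenyl]aluminium | C=C([Si](C)(C)C)[Al](CC(C)C)CC(C)C | intermediate
4 | diisobutylaluminium (S)-3-methyl-3-[1-(trimethylsilyl)ethenyl]cyclopent-1-en-1-olate | CC(C)C[Al](CC(C)C)OC1=C[C@@](C)(C(=C)[Si](C)(C)C)CC1 | intermediate
5 | (S)-trimethyl({3-methyl-3-[1-(trimethylsilyl)ethenyl]cyclopent-1-en-1-yl}oxy)silane | C[Si](C)(C)OC1=C[C@@](C)(C(=C)[Si](C)(C)C)CC1 | intermediate
6 | formaldehyde | C=O | starting material
7 | lithium (S)-3-methyl-3-[1-(trimethylsilyl)ethenyl]cyclopent-1-en-1-olate | [Li]OC1=C[C@@](C)(C(=C)[Si](C)(C)C)CC1 | intermediate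
8 | (2S,3S)-2-(hydroxymethyl)-3-methyl-3-[1-(trimethylsilyl)ethenyl]cyclopentan-1-one | O=C1CC[C@](C)(C(=C)[Si](C)(C)C)[C@H]1CO | intermediate
9 | (2S,3S)-2-{[tert-butyl(diphenyl)silyl]oxymethyl}-3-methyl-3-[1-(trimethylsilyl)ethenyl]cyclopentan-1-one | O=C1CC[C@](C)(C(=C)[Si](C)(C)C)[C@H]1CO[Si](c2ccccc2)(c2ccccc2)C(C)(C)C | intermediate
10 | (2S,3R)-2-{[tert-butyl(diphenyl)silyl]oxymethyl}-3-ethenyl-3-methylcyclopentan-1-one | O=C1CC[C@](C)(C=C)[C@H]1CO[Si](c2ccccc2)(c2ccccc2)C(C)(C)C | intermediate
11 | isopropylmagnesium chloride | CC(C)[Mg]Cl | starting material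
12 | (1R,2S,3R)-2-{[tert-butyl(diphenyl)silyl]oxymethyl}-3-ethenyl-3-methyl-1-(propan-2-yl)cyclopentan-1-ol | CC(C)[C@]1(O)CC[C@](C)(C=C)[C@H]1CO[Si](c2ccccc2)(c2ccccc2)C(C)(C)C | intermediate
13 | 9-{2-[(1S,2S,3R)-2-{[tert-butyl(diphenyl)silyl]oxymethyl}-3-hydroxy-1-methyl-3-(propan-2-yl)cyclopentyl]ethyl}-9-borabicyclo[3.3.1]nonane | CC(C)[C@]1(O)CC[C@](C)(CCB2C3CCCC2CCC3)[C@H]1CO[Si](c4ccccc4)(c4ccccc4)C(C)(C)C | intermediate
14 | (1R,2S,3R)-2-{[tert-butyl(diphenyl)silyl]oxymethyl}-3-(2-hydroxyethyl)-3-methyl-1-(propan-2-yl)cyclopentan-1-ol | CC(C)[C@]1(O)CC[C@](C)(CCO)[C@H]1CO[Si](c2ccccc2)(c2ccccc2)C(C)(C)C | intermediate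
15 | 2-[(1R,2S,3R)-2-{[tert-butyl(diphenyl)silyl]oxymethyl}-3-hydroxy-1-methyl-3-(propan-2-yl)cyclopentyl]acetaldehyde | CC(C)[C@]1(O)CC[C@](C)(CC=O)[C@H]1CO[Si](c2ccccc2)(c2ccccc2)C(C)(C)C | intermediate
16 | 2-bromopropene | CC(Br)=C | starting material
17 | isopropenylmagnesium bromide | CC(=C)[Mg]Br | intermediate
18 | (1R,2S,3R)-2-{[tert-butyl(diphenyl)silyl]oxymethyl}-3-(2-hydroxy-3-methylbut-3-en-1-yl)-3-methyl-1-(propan-2-yl)cyclopentan-1-ol, both side-chain carbinol epimers | CC(C)[C@]1(O)CC[C@](C)(CC(O)C(C)=C)[C@H]1CO[Si](c2ccccc2)(c2ccccc2)C(C)(C)C | intermediate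
19 | (1R,2S,3R)-3-(2-hydroxy-3-methylbut-3-en-1-yl)-2-(hydroxymethyl)-3-methyl-1-(propan-2-yl)cyclopentan-1-ol, both side-chain carbinol epimers | CC(C)[C@]1(O)CC[C@](C)(CC(O)C(C)=C)[C@H]1CO | intermediate
20 | (1R,2R,5R)-2-hydroxy-5-methyl-5-(3-methyl-2-oxobut-3-en-1-yl)-2-(propan-2-yl)cyclopentane-1-carbaldehyde | CC(C)[C@]1(O)CC[C@](C)(CC(=O)C(C)=C)[C@H]1C=O | intermediate
21 | (1R,4R,5S,6S)-4,6-dihydroxydaucan-9-one, both C8 epimers | CC1C[C@H](O)[C@@H]2[C@](C)(CC[C@@]2(O)C(C)C)CC1=O | intermediate
22 | p-coumaric acid | OC(=O)/C=C/c1ccc(O)cc1 | starting material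
23 | tert-butyldimethylsilyl (E)-3-{4-[(tert-butyldimethylsilyl)oxy]phenyl}prop-2-enoate | CC(C)(C)[Si](C)(C)OC(=O)/C=C/c1ccc(O[Si](C)(C)C(C)(C)C)cc1 | intermediate
24 | (E)-3-{4-[(tert-butyldimethylsilyl)oxy]phenyl}prop-2-enoic acid | OC(=O)/C=C/c1ccc(O[Si](C)(C)C(C)(C)C)cc1 | intermediate
25 | (1R,4R,5S,6S)-4-hydroxy-9-oxodaucan-6-yl (E)-3-{4-[(tert-butyldimethylsilyl)oxy]phenyl}prop-2-enoate, both C8 epimers | CC1C[C@H](OC(=O)/C=C/c3ccc(O[Si](C)(C)C(C)(C)C)cc3)[C@@H]2[C@](C)(CC[C@@]2(O)C(C)C)CC1=O | intermediate
26 | (1R,4R,5S,6S)-4,9-bis(trimethylsilyloxy)dauc-8-en-6-yl (E)-3-{4-[(tert-butyldimethylsilyl)oxy]phenyl}prop-2-enoate | CC=1C[C@H](OC(=O)/C=C/c3ccc(O[Si](C)(C)C(C)(C)C)cc3)[C@@H]2[C@](C)(CC[C@@]2(O[Si](C)(C)C)C(C)C)CC=1O[Si](C)(C)C | intermediate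
27 | (1R,4R,5S,6S)-9-oxo-4-(trimethylsilyloxy)dauc-7-en-6-yl (E)-3-{4-[(tert-butyldimethylsilyl)oxy]phenyl}prop-2-enoate | CC1=C[C@H](OC(=O)/C=C/c3ccc(O[Si](C)(C)C(C)(C)C)cc3)[C@@H]2[C@](C)(CC[C@@]2(O[Si](C)(C)C)C(C)C)CC1=O | intermediate
28 | (1R,4R,5S,6S)-4-hydroxy-9-oxodauc-7-en-6-yl (E)-3-(4-hydroxyphenyl)prop-2-enoate (CNP0310968.1) | CC1=C[C@H](OC(=O)/C=C/c2ccc(O)cc2)[C@@H]2[C@](C)(CC[C@@]2(O)C(C)C)CC1=O | target

Total step count: 16 (15 in the main line and step 12 for the acid partner). Longest linear sequence: 15 steps (from 1 to 28 through steps 1–11 and 13–16).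

The three steps most likely to fail

Step 11. What may go wrong is poor facial selectivity at the ketyl carbon, C7 bonding to the face of C6 that leaves the oxygen syn to the C1 methyl, alongside some simple reduction or dimerisation of the aldehyde. The fallback sets out from 20 and accepts the cyclisation product with the opposite C6 configuration, (1R,4R,5S,6R)-4,6-dihydroxydaucan-9-one F1. This alcohol would not be acylated with retention but esterified with acid 24 in a Mitsunobu reaction (PPh3, diisopropyl azodicarboxylate, toluene, 0 °C → rt), in which the activated C6 oxygen is displaced by the carboxylate with inversion. The route is rejoined at ester 25.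

Step 5. What may go wrong is enolisation of the hindered ketone, or β-hydride transfer from the secondary Grignard reagent, overtaking addition. The fallback replaces the preformed, basic organomagnesium reagent by a Barbier-type reductive coupling. Ketone 10 and 2-iodopropane would be treated together with SmI2 and HMPA in THF at rt, so that a non-basic secondary alkylsamarium is generated in the presence of the carbonyl group and adds on the same face. It sets out from 10 and comes back at 12, and it makes no compound outside the list (F0).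

Step 4. What may go wrong is acid-induced epimerisation at C5 through the enol, or loss of the silyl ether, during protodesilylation. The fallback removes silicon without acid in two operations. Iododesilylation of 9 with N-iodosuccinimide in hexafluoroisopropanol/CH2Cl2 at 0 °C would give the vinyl iodide (2S,3S)-2-{[tert-butyl(diphenyl)silyl]oxymethyl}-3-(1-iodoethenyl)-3-methylcyclopentan-1-one F2. Its carbon–iodine bond would then be reduced with Bu3SnH and catalytic Pd(PPh3)4 in THF at rt. It sets out from 9 and comes back at 10.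

Further compounds
F1 | step 11 | (1R,4R,5S,6R)-4,6-dihydroxydaucan-9-one (6-epimer of 21, both C8 epimers) | CC1C[C@@H](O)[C@@H]2[C@](C)(CC[C@@]2(O)C(C)C)CC1=O
F0 | step 5 | none | none
F2 | step 4 | (2S,3S)-2-{[tert-butyl(diphenyl)silyl]oxymethyl}-3-(1-iodoethenyl)-3-methylcyclopentan-1-one | O=C1CC[C@](C)(C(I)=C)[C@H]1CO[Si](c2ccccc2)(c2ccccc2)C(C)(C)C
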